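The constants belong to no real substance; the result is computed.

Early on, the partner in these flasks is drawn towards target, towards the isomer of the product and towards decomposed reagent, and the question is how much stands as target at the end.

the same everywhere: starting material 0.44 M; partner 0.308 M; protic impurity 8.80 mM; time 3.0 min

|  | temperature |
|---|---|
| dawn | 15 °C |
| noon | −10 °C |
| winter | 65 °C |
| summer | 40 °C |

    starting material + partner ⇌ target (K1 = 1.8 M⁻¹, k1 = 0.045 M⁻¹ s⁻¹, Ea1 = 44.0 kJ mol⁻¹, ΔH1 = −20.0 kJ mol⁻¹)
    starting material + partner ⇌ isomer of the product (K2 = 15 M⁻¹, k2 = 0.023 M⁻¹ s⁻¹, Ea2 = 60.0 kJ mol⁻¹, ΔH2 = −57.0 kJ mol⁻¹)
    starting material + protic impurity → quenched substrate (k3 = 0.88 M⁻¹ s⁻¹, Ea3 = 43.0 kJ mol⁻¹)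
    crystals ⇌ target, rate k4*(cs4 - [target]) while solid is left; crystals form when [target] > cs4 (cs4 = 0.11 M, k4 = 0.11 s⁻¹)
    partner → decomposed reagent (k5 = 0.0051 s⁻¹, Ea5 = 86.0 kJ mol⁻¹)
    (constants at 40 °C)

- target is meant together with its crystals
- solid, in amounts per volume of the solution: crystals
- the list of constants is for 40 °C, to be carried to other temperatures by the activation energies and enthalpies

1. the flask with the highest amount of target, in percent of the starting material charged ("all alike" if they lie within 1.5 percentage points) (dawn / noon / winter / summer / all alike)
2. final target, as a percentage of the starting material charged, in dawn
3. final target, as a percentage of the starting material charged, in noon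
4. final target, as a percentage of the starting material charged, in winter
5. final target, as a percentage of the starting material charged, in summer

The carried quantity is the drain number D: the natural-log count by which the run shrinks the pool of partner plus target once the two stand in equilibrium. The pool leaks through the decomposition constant plus the isomer constant times c(starting material), with the isomer counted as lost and c(starting material) held at its charge. That leak acts on the free share of the pool, one over one plus K times c(starting material), and D is the result multiplied by the time. The even case is D = 0.693, where the pool keeps as much as it loses. In winter D = 14.2, and in summer it is 1.53, both above even. My reckoning therefore takes the equilibrium share of the drained pool: 6.71% in summer and <0.001% in winter, the latter a low figure with the isomer counted as lost.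

The colder flasks need a second clock, the fill time, one over the forward constant times c(starting material) plus c(partner) plus one over K. At dawn the forward constant 0.0104 M⁻¹ s⁻¹ and K of 3.51 M⁻¹ give 93.2 s, and D is 0.118, below even. Filling therefore gives the dawn figure, 25.5%. At noon the forward constant 0.00181 M⁻¹ s⁻¹ gives a fill time of 10.5 min, longer than the run, and the figure is 8.75%. The reckoning puts dawn first.

Turned round: for summer to overtake dawn on this reckoning, its D of 1.53 would have to fall to 0.194.

The forecast, made separately, names dawn, with 22.8% at dawn, 8.6% at noon, 0.2% in winter and 8% in summer. Of summer it says: “It then drains back as the partner decomposes and the more stable isomer accumulates”. Its winter figure stands above the reckoning here.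

The simulation gives dawn as highest, with 23.0% at dawn, 8.52% at noon, 8.02% in summer and 0.296% in winter. A neighbour of winter is charged with 0.12 M of partner, 0.273 equiv; the partner charge does not enter D, which stays at 14.2 on the reckoning. The reckoning then scales target with the charge, by a factor 0.390. The neighbour ends at 0.131%, a factor 0.443 of winter, with 0.98% of its partner left.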